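**Retrosynthetic overview**
- Target ⇒ 2-henicosyl-5-methyl-1,4-benzoquinone. Both ring C–OH bonds are disconnected together, as a twofold ring C–H → C–O conversion in the last step.
- Quinone ⇒ 1-henicosyl-2,5-dimethoxy-4-methylbenzene, by oxidative demethylation.
- Ether ⇒ 1,4-dimethoxy-2,5-dimethylbenzene + 1-bromoicosane. The benzylic carbon plus C20 gives the C21 chain, and the para relation of methyl and chain comes with the purchased arene.
- Rings: none is built, because the only ring is the purchased benzene ring. Two oxiranes appear and vanish inside the last flask.

Assumption: the side chain is read as unbranched henicosyl (C21), and the target has no stereocentre (achiral), so no enantiomer question arises.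

**Step 1**
Reactants: 1 1,4-dimethoxy-2,5-dimethylbenzene; 2 1-bromoicosane
Product: 4 1-henicosyl-2,5-dimethoxy-4-methylbenzene, via benzylpotassium 3 (not isolated)
Conditions: 1 (1.25 equiv), n-BuLi, KOtBu, 2,2,6,6-tetramethylpiperidine (1.25 equiv each), THF, −78 °C, 30 min; then 2 (1.0 equiv) in THF, −78 °C → rt; H2O
Reagents that add atoms: none
Why: Lateral (benzylic) metalation by the mixed n-BuLi/KOtBu/amine superbase, in which potassium tetramethylpiperidide equilibrates any ring anion to the more stable benzylic potassium species 3, followed by SN2 alkylation of the primary bromide, adds C20 to the benzylic carbon, gives a single constitutional isomer because the two methyl groups of 1 are equivalent, and creates no stereocentre.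

**Step 2**
Reactants: 4 1-henicosyl-2,5-dimethoxy-4-methylbenzene
Product: 5 2-henicosyl-5-methyl-1,4-benzoquinone
Conditions: (NH4)2Ce(NO3)6 (2.5 equiv), MeCN/CH2Cl2/H2O, 0 °C → rt, 1 h
Reagents that add atoms: water, O
Why: Oxidative demethylation of a hydroquinone dimethyl ether by tetravalent cerium (two one-electron oxidations, water attacks the two ipso carbons and methanol leaves) is fast for electron-rich 1,4-dimethoxyarenes, leaves the saturated chain and the ring methyl untouched, and creates no stereocentre.

**Step 3**
Reactants: 5 2-henicosyl-5-methyl-1,4-benzoquinone
Product: 8 2-henicosyl-3,6-dihydroxy-5-methyl-1,4-benzoquinone, via quinone bis-epoxide 6 (not isolated), via dipotassium salt 7 (not isolated)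
Conditions: t-BuOOH (5.5 M in decane, 2.05 equiv) premixed with KOtBu (0.1 equiv), THF, 0 °C, then 5, 2 h; then KOtBu (2.3 equiv), 0 → 40 °C, Ar; then 1 M HCl
Reagents that add atoms: tert-butyl hydroperoxide, CC(C)(C)OO
Why: Proposed new method: twofold vicarious C–H hydroxylation of a 2,5-dialkylbenzoquinone in one flask, in which t-BuOOK adds in conjugate fashion to each unsubstituted ring carbon and the enolate closes on the O–O bond (Weitz–Scheffer epoxidation, catalytic in base, run on both C=C bonds while the ring is still neutral and electrophilic, the mono-epoxide being an ene-dione at least as reactive as 5) to give 6, after which stoichiometric KOtBu removes the only acidic protons, the two oxirane C–H alpha to a carbonyl, so that each oxirane opens by E1cB cleavage of its C(alkyl)–O bond and the oxygen stays on the former C–H carbon (an unclosed peroxide adduct would reach the same enolate by Kornblum–DeLaMare-type elimination), which fixes the 3,6-regiochemistry, erases the four transient stereocentres (the target has none) and is driven by formation of the doubly vinylogous carboxylate 7; the closest known reaction types are the alkaline peroxide epoxidation of 2-methyl-1,4-naphthoquinone with separate isomerisation of the isolated oxide to the hydroxyquinone, the base-induced epoxy ketone to diosphenol rearrangement, and the vicarious nucleophilic hydroxylation of nitroarenes with t-BuOOH/KOtBu, none of which has been shown twice on one benzoquinone ring to deliver a 2,5-dihydroxyquinone.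

**Compound list**
1 | 1,4-dimethoxy-2,5-dimethylbenzene | COc1cc(C)c(OC)cc1C | starting material
2 | 1-bromoicosane | CCCCCCCCCCCCCCCCCCCCBr | starting material
3 | (2,5-dimethoxy-4-methylbenzyl)potassium | [K+].[CH2-]c1cc(OC)c(C)cc1OC | intermediate (not isolated)
4 | 1-henicosyl-2,5-dimethoxy-4-methylbenzene | CCCCCCCCCCCCCCCCCCCCCc1cc(OC)c(C)cc1OC | intermediate
5 | 2-henicosyl-5-methyl-1,4-benzoquinone | CCCCCCCCCCCCCCCCCCCCCC1=CC(=O)C(C)=CC1=O | intermediate
6 | 1-henicosyl-5-methyl-4,8-dioxatricyclo[5.1.0.0(3,5)]octane-2,6-dione (2,3:5,6-bis-epoxide of 5; racemic syn/anti mixture, no defined configuration, all stereocentres erased in the same flask) | CCCCCCCCCCCCCCCCCCCCCC12OC1C(=O)C1(C)OC1C2=O | intermediate (not isolated)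
7 | dipotassium 2-henicosyl-5-methyl-3,6-dioxocyclohexa-1,4-diene-1,4-diolate | CCCCCCCCCCCCCCCCCCCCCC1=C([O-])C(=O)C(C)=C([O-])C1=O.[K+].[K+] | intermediate (not isolated)
8 | 2-henicosyl-3,6-dihydroxy-5-methyl-1,4-benzoquinone (= 2,5-dihydroxy-3-henicosyl-6-methyl-1,4-benzoquinone; achiral) | CCCCCCCCCCCCCCCCCCCCCC1=C(O)C(=O)C(C)=C(O)C1=O | target

**Total step count:** 3. **Longest linear sequence:** 3.

**Steps most likely to fail (highest risk first)**

1. **Step 3 (proposed new step).**
   - Premature opening of the first oxirane gives an acidic hydroxyquinone. This quenches the catalytic base and deactivates the second C=C.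
   - The oxirane C–H bonds are poorly aligned with the carbonyl. The second opening is slower still, because its acidifying carbonyl already belongs to a vinylogous carboxylate.
   - The alkylquinone can be deprotonated at its side chains if free alkoxide builds up.
   - Leftover peroxide can degrade the hydroxyquinone anion by ring contraction with chain shortening.
   - Fallback (known chemistry): it sets out from 5 and comes back to the route at 7. Quinone 5 is treated with Br2 (2.5 equiv) in CHCl3/AcOH in the dark, rt → 50 °C. Addition and dehydrobromination at both free ring positions, as in the classical dibromination of thymoquinone, give 2,5-dibromo-3-henicosyl-6-methyl-1,4-benzoquinone F1. Heating F1 with KOH in aqueous MeOH/THF replaces both bromides by hydroxide through addition–elimination and gives the dipotassium salt 7. Acidification of 7 gives 8.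

2. **Step 1.**
   - Ring metalation ortho to a methoxy group can compete with benzylic metalation.
   - The long bromide can undergo E2 elimination, and it is poorly soluble in cold THF.
   - Proton exchange can lead to double alkylation.
   - Fallback: it sets out from 2 and comes back at 4, with the polarity reversed (alkyl nucleophile, benzylic electrophile). Commercial 2,5-dimethoxy-4-methylbenzaldehyde F2 is treated with icosylmagnesium bromide F3 (from 2 and Mg turnings in THF). Aqueous work-up gives racemic 1-(2,5-dimethoxy-4-methylphenyl)henicosan-1-ol F4. Ionic hydrogenation (Et3SiH, CF3CO2H, CH2Cl2, 0 °C) then removes the benzylic hydroxyl group and its stereocentre to give 4.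

3. **Step 2.**
   - The waxy substrate may react slowly in the aqueous medium.
   - The radical cation can then dimerise to a biaryl diquinone or be trapped at a benzylic position.
   - Fallback: it sets out from 4 and comes back at 5, separating ether cleavage from oxidation. BBr3 (2.5 equiv, CH2Cl2, −78 °C → rt) cleaves both ethers without any oxidant to give 2-henicosyl-5-methylbenzene-1,4-diol F5. Ag2O (Et2O/THF, Na2SO4, rt) then dehydrogenates F5 to 5.

**Further compounds**
F1 | step 3 | 2,5-dibromo-3-henicosyl-6-methyl-1,4-benzoquinone | CCCCCCCCCCCCCCCCCCCCCC1=C(Br)C(=O)C(C)=C(Br)C1=O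
F2 | step 1 | 2,5-dimethoxy-4-methylbenzaldehyde (bought) | COc1cc(C=O)c(OC)cc1C
F3 | step 1 | icosylmagnesium bromide | CCCCCCCCCCCCCCCCCCCC[Mg]Br
F4 | step 1 | 1-(2,5-dimethoxy-4-methylphenyl)henicosan-1-ol (racemic) | CCCCCCCCCCCCCCCCCCCCC(O)c1cc(OC)c(C)cc1OC
F5 | step 2 | 2-henicosyl-5-methylbenzene-1,4-diol | CCCCCCCCCCCCCCCCCCCCCc1cc(O)c(C)cc1O
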